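In ring A the neighbouring carbons C8a and C4a carry the pyranone oxygen O1 and the ketone carbon C4, an ortho oxygen/acyl pattern that is the formal adduct of an aryne with the hydroxyl and ester termini of a β-hydroxy ester. In one operation, 3,5-bis(benzyloxy)benzyne (from its 2-silylaryl triflate and fluoride) is O-arylated at C8a by ethyl (S)-3-hydroxy-3-phenylpropanoate and the aryl anion formed at C4a acylates on the ester, closing ring C with the C2 stereocentre carried in intact. The two oligo(2-benzyloxybenzyl) arms, made by iterative benzylic Suzuki couplings, are then attached at C8 and C6 by iodination and Negishi coupling before global hydrogenolysis.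

Key step: step 9

Remark: compounds 1, 2, 9 and 14 are assumed to be commercially available; ring atoms are named by flavanone numbering (O1, C2, C3, C4, C4a, C5 to C8, C8a); step 10 assumes that the flavanone follows the C8 preference of 5,7-dialkoxyflavonoids in electrophilic iodination.

Step 1
Reactants: 1 2-(benzyloxy)benzyl bromide; 2 [4-(benzyloxy)-3-formylphenyl]boronic acid
Product: 3 2-(benzyloxy)-5-[2-(benzyloxy)benzyl]benzaldehyde
Conditions: Pd(PPh3)4 (cat.), K2CO3, DME/H2O, 80 °C
Reagents that add atoms: none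
Why: Suzuki–Miyaura sp3–sp2 cross-coupling, in which zerovalent palladium inserts readily into the benzylic C–Br bond and the boronic acid delivers its aryl group at the carbon para to the benzyloxy group, while the aldehyde is inert to aqueous carbonate.

Step 2
Reactants: 3 2-(benzyloxy)-5-[2-(benzyloxy)benzyl]benzaldehyde
Product: 4 {2-(benzyloxy)-5-[2-(benzyloxy)benzyl]phenyl}methanol
Conditions: NaBH4, THF/MeOH, 0 °C
Reagents that add atoms: none
Why: Borohydride reduction of the aryl aldehyde to the benzylic alcohol is chemoselective in the presence of aryl benzyl ethers and the diarylmethane unit.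

Step 3
Reactants: 4 {2-(benzyloxy)-5-[2-(benzyloxy)benzyl]phenyl}methanol
Product: 5 2-(benzyloxy)-5-[2-(benzyloxy)benzyl]benzyl chloride
Conditions: SOCl2, DMF (cat.), CH2Cl2, 0 °C to rt
Reagents that add atoms: thionyl chloride, O=S(Cl)Cl
Why: Deoxychlorination of the benzylic alcohol through its chlorosulfite gives a chloride that serves both as the next Suzuki electrophile and later as the substrate for zinc insertion.

Step 4
Reactants: 5 2-(benzyloxy)-5-[2-(benzyloxy)benzyl]benzyl chloride; 2 [4-(benzyloxy)-3-formylphenyl]boronic acid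
Product: 6 2-(benzyloxy)-5-{2-(benzyloxy)-5-[2-(benzyloxy)benzyl]benzyl}benzaldehyde
Conditions: Pd(OAc)2 (cat.), SPhos (2-dicyclohexylphosphino-2′,6′-dimethoxybiphenyl), K3PO4, toluene/H2O, 80 °C
Reagents that add atoms: none
Why: A second benzylic Suzuki–Miyaura coupling, in which the electron-rich biaryl phosphine promotes oxidative addition into the benzylic C–Cl bond, appends the third oxygenated ring with its aldehyde handle.

Step 5
Reactants: 6 2-(benzyloxy)-5-{2-(benzyloxy)-5-[2-(benzyloxy)benzyl]benzyl}benzaldehyde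
Product: 7 (2-(benzyloxy)-5-{2-(benzyloxy)-5-[2-(benzyloxy)benzyl]benzyl}phenyl)methanol
Conditions: NaBH4, THF/MeOH, 0 °C
Reagents that add atoms: none
Why: Chemoselective borohydride reduction of the aldehyde, as in step 2.

Step 6
Reactants: 7 (2-(benzyloxy)-5-{2-(benzyloxy)-5-[2-(benzyloxy)benzyl]benzyl}phenyl)methanol
Product: 8 2-(benzyloxy)-5-{2-(benzyloxy)-5-[2-(benzyloxy)benzyl]benzyl}benzyl chloride
Conditions: SOCl2, DMF (cat.), CH2Cl2, 0 °C to rt
Reagents that add atoms: thionyl chloride, O=S(Cl)Cl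
Why: Deoxychlorination via the chlorosulfite, as in step 3, furnishes the electrophile for the later zinc insertion.

Step 7
Reactants: 9 3,5-bis(benzyloxy)phenol
Product: 10 3,5-bis(benzyloxy)-2-bromophenol
Conditions: NBS (1.0 equiv), i-Pr2NH (cat.), CH2Cl2, −78 to 0 °C
Reagents that add atoms: N-bromosuccinimide, O=C1CCC(=O)N1Br
Why: Amine-catalysed ortho-selective electrophilic aromatic bromination of the phenol, in which the two ortho carbons are equivalent and the para carbon C4 is shielded by its two flanking benzyloxy groups.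

Step 8
Reactants: 10 3,5-bis(benzyloxy)-2-bromophenol
Product: 13 3,5-bis(benzyloxy)-2-(trimethylsilyl)phenyl trifluoromethanesulfonate, via aryl trimethylsilyl ether 11 (not isolated), via lithium 2-silylphenoxide 12 (not isolated)
Conditions: HMDS, THF, 70 °C, then evaporation; n-BuLi, THF, −100 to −80 °C; Tf2O, −100 °C to rt
Reagents that add atoms: hexamethyldisilazane, C[Si](C)(C)N[Si](C)(C)C; trifluoromethanesulfonic anhydride, O=S(=O)(OS(=O)(=O)C(F)(F)F)C(F)(F)F
Why: O-Silylation followed by bromine–lithium exchange triggers a 1,3 O-to-C silyl shift (retro-Brook rearrangement) and the liberated lithium phenoxide is triflated in the same flask, the standard route to 2-(trimethylsilyl)aryl triflate aryne precursors.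

Step 9
Reactants: 13 3,5-bis(benzyloxy)-2-(trimethylsilyl)phenyl trifluoromethanesulfonate; 14 ethyl (S)-3-hydroxy-3-phenylpropanoate
Product: 17 (S)-5,7-bis(benzyloxy)-2-phenylchroman-4-one, via aryne 15 (not isolated), via aryl caesium adduct 16 (not isolated)
Conditions: 13 (1.2 equiv), CsF (4 equiv), THF, 65 °C
Reagents that add atoms: none
Why: Proposed new method: fluoride removes the silyl group of 13 and triflate leaves to give aryne 15; the hydroxyl oxygen of 14, activated by hydrogen bonding to fluoride, adds to the aryne carbon remote from the flanking benzyloxy group (the future C8a), so that the carbanion of 16 sits at the future C4a, where it attacks the tethered ester and expels ethoxide. The closest known reaction type is the fluoride-mediated annulation of arynes with salicylate or anthranilate esters (O- or N-arylation followed by acyl substitution by the aryl anion), which gives xanthones and acridones but has not been shown with an aliphatic β-hydroxy ester. Ring C closes by 6-exo-trig attack of the aryl carbanion on the ester carbonyl. No stereocentre is formed: the C2 configuration is that of 14, whose C–O bond is never broken. The step needs regioselective addition to the aryne, secured by the inductively withdrawing benzyloxy group next to the triple bond, which polarises it toward attack at the distal carbon, and acyl transfer faster than protonation of 16, favoured by the six-membered transition state in aprotic THF; the sparingly soluble CsF keeps the medium weakly basic, which should limit retro-aldol cleavage of 14 and retro-oxa-Michael racemisation of 17.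

Step 10
Reactants: 17 (S)-5,7-bis(benzyloxy)-2-phenylchroman-4-one
Product: 18 (S)-5,7-bis(benzyloxy)-8-iodo-2-phenylchroman-4-one
Conditions: NIS (1.0 equiv), CF3CO2H (cat.), MeCN, 0 °C to rt, dark
Reagents that add atoms: N-iodosuccinimide, O=C1CCC(=O)N1I
Why: Electrophilic aromatic iodination of the trioxygenated ring A should occur at C8 because C6 is flanked by two benzyloxy groups, in line with the usual C8 preference of 5,7-dialkoxyflavonoids, and the unactivated phenyl rings do not compete.

Step 11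
Reactants: 18 (S)-5,7-bis(benzyloxy)-8-iodo-2-phenylchroman-4-one; 5 2-(benzyloxy)-5-[2-(benzyloxy)benzyl]benzyl chloride
Product: 20 (S)-5,7-bis(benzyloxy)-8-{2-(benzyloxy)-5-[2-(benzyloxy)benzyl]benzyl}-2-phenylchroman-4-one, via benzylic zinc chloride 19 (not isolated)
Conditions: 5, Zn dust, LiCl, THF, 25 °C, decanted from excess Zn; then 18, Pd(OAc)2 (cat.), SPhos, THF, 25 to 50 °C
Reagents that add atoms: none
Why: LiCl-promoted zinc insertion into the benzylic chloride followed by Negishi cross-coupling joins the arm to C8 under neutral conditions that tolerate the ketone and do not epimerise C2.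

Step 12
Reactants: 20 (S)-5,7-bis(benzyloxy)-8-{2-(benzyloxy)-5-[2-(benzyloxy)benzyl]benzyl}-2-phenylchroman-4-one
Product: 21 (S)-5,7-bis(benzyloxy)-8-{2-(benzyloxy)-5-[2-(benzyloxy)benzyl]benzyl}-6-iodo-2-phenylchroman-4-one
Conditions: NIS (1.05 equiv), MeCN/CH2Cl2, 0 °C to rt, dark
Reagents that add atoms: N-iodosuccinimide, O=C1CCC(=O)N1I
Why: Electrophilic aromatic iodination at C6, the only free position of ring A and, with two ortho and one para oxygen, far more nucleophilic than the monoalkoxy rings of the C8 arm, so that acid-free NIS should discriminate.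

Step 13
Reactants: 21 (S)-5,7-bis(benzyloxy)-8-{2-(benzyloxy)-5-[2-(benzyloxy)benzyl]benzyl}-6-iodo-2-phenylchroman-4-one; 8 2-(benzyloxy)-5-{2-(benzyloxy)-5-[2-(benzyloxy)benzyl]benzyl}benzyl chloride
Product: 23 (S)-5,7-bis(benzyloxy)-6-(2-(benzyloxy)-5-{2-(benzyloxy)-5-[2-(benzyloxy)benzyl]benzyl}benzyl)-8-{2-(benzyloxy)-5-[2-(benzyloxy)benzyl]benzyl}-2-phenylchroman-4-one, via benzylic zinc chloride 22 (not isolated)
Conditions: 8, Zn dust, LiCl, THF, 25 °C, decanted from excess Zn; then 21, Pd(OAc)2 (cat.), SPhos, THF, 60 °C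
Reagents that add atoms: none
Why: Negishi cross-coupling as in step 11, in which the bulky electron-rich biaryl phosphine supports oxidative addition and reductive elimination at the doubly ortho-substituted C6 iodide.

Step 14
Reactants: 23 (S)-5,7-bis(benzyloxy)-6-(2-(benzyloxy)-5-{2-(benzyloxy)-5-[2-(benzyloxy)benzyl]benzyl}benzyl)-8-{2-(benzyloxy)-5-[2-(benzyloxy)benzyl]benzyl}-2-phenylchroman-4-one
Product: 24 sarmentosumin D
Conditions: H2 (1 atm), Pd/C (10 wt%), EtOAc/MeOH, 25 °C
Reagents that add atoms: none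
Why: Catalytic hydrogenolysis cleaves all seven aryl benzyl ethers at atmospheric pressure, conditions under which the diarylmethane bridges, the ketone and the benzylic C2–O1 bond of flavanones normally survive and C2 is not epimerised.

Compound list
1 | 2-(benzyloxy)benzyl bromide | BrCc1ccccc1OCc1ccccc1 | starting material
2 | [4-(benzyloxy)-3-formylphenyl]boronic acid | O=Cc1cc(B(O)O)ccc1OCc1ccccc1 | starting material
3 | 2-(benzyloxy)-5-[2-(benzyloxy)benzyl]benzaldehyde | O=Cc1cc(Cc2ccccc2OCc2ccccc2)ccc1OCc1ccccc1 | intermediate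
4 | {2-(benzyloxy)-5-[2-(benzyloxy)benzyl]phenyl}methanol | OCc1cc(Cc2ccccc2OCc2ccccc2)ccc1OCc1ccccc1 | intermediate
5 | 2-(benzyloxy)-5-[2-(benzyloxy)benzyl]benzyl chloride | ClCc1cc(Cc2ccccc2OCc2ccccc2)ccc1OCc1ccccc1 | intermediate
6 | 2-(benzyloxy)-5-{2-(benzyloxy)-5-[2-(benzyloxy)benzyl]benzyl}benzaldehyde | O=Cc1cc(Cc2cc(Cc3ccccc3OCc3ccccc3)ccc2OCc2ccccc2)ccc1OCc1ccccc1 | intermediate
7 | (2-(benzyloxy)-5-{2-(benzyloxy)-5-[2-(benzyloxy)benzyl]benzyl}phenyl)methanol | OCc1cc(Cc2cc(Cc3ccccc3OCc3ccccc3)ccc2OCc2ccccc2)ccc1OCc1ccccc1 | intermediate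
8 | 2-(benzyloxy)-5-{2-(benzyloxy)-5-[2-(benzyloxy)benzyl]benzyl}benzyl chloride | ClCc1cc(Cc2cc(Cc3ccccc3OCc3ccccc3)ccc2OCc2ccccc2)ccc1OCc1ccccc1 | intermediate
9 | 3,5-bis(benzyloxy)phenol | Oc1cc(OCc2ccccc2)cc(OCc2ccccc2)c1 | starting material
10 | 3,5-bis(benzyloxy)-2-bromophenol | Oc1cc(OCc2ccccc2)cc(OCc2ccccc2)c1Br | intermediate
11 | [3,5-bis(benzyloxy)-2-bromophenoxy]trimethylsilane (not isolated) | C[Si](C)(C)Oc1cc(OCc2ccccc2)cc(OCc2ccccc2)c1Br | intermediate
12 | lithium 3,5-bis(benzyloxy)-2-(trimethylsilyl)phenolate (not isolated) | [Li+].[O-]c1cc(OCc2ccccc2)cc(OCc2ccccc2)c1[Si](C)(C)C | intermediate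
13 | 3,5-bis(benzyloxy)-2-(trimethylsilyl)phenyl trifluoromethanesulfonate | C[Si](C)(C)c1c(OS(=O)(=O)C(F)(F)F)cc(OCc2ccccc2)cc1OCc1ccccc1 | intermediate
14 | ethyl (S)-3-hydroxy-3-phenylpropanoate | CCOC(=O)C[C@@H](c1ccccc1)O | starting material
15 | 3,5-bis(benzyloxy)benzyne (not isolated) | C1#CC(OCc2ccccc2)=CC(OCc2ccccc2)=C1 | intermediate
16 | ethyl (S)-3-[3,5-bis(benzyloxy)-2-caesiophenoxy]-3-phenylpropanoate (not isolated) | CCOC(=O)C[C@@H](c1ccccc1)Oc1cc(OCc2ccccc2)cc(OCc2ccccc2)c1[Cs] | intermediate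
17 | (S)-5,7-bis(benzyloxy)-2-phenylchroman-4-one | O=C1C[C@@H](c2ccccc2)Oc2cc(OCc3ccccc3)cc(OCc3ccccc3)c21 | intermediate
18 | (S)-5,7-bis(benzyloxy)-8-iodo-2-phenylchroman-4-one | O=C1C[C@@H](c2ccccc2)Oc2c(I)c(OCc3ccccc3)cc(OCc3ccccc3)c21 | intermediate
19 | {2-(benzyloxy)-5-[2-(benzyloxy)benzyl]benzyl}zinc chloride (not isolated) | Cl[Zn]Cc1cc(Cc2ccccc2OCc2ccccc2)ccc1OCc1ccccc1 | intermediate
20 | (S)-5,7-bis(benzyloxy)-8-{2-(benzyloxy)-5-[2-(benzyloxy)benzyl]benzyl}-2-phenylchroman-4-one | O=C1C[C@@H](c2ccccc2)Oc2c(Cc3cc(Cc4ccccc4OCc4ccccc4)ccc3OCc3ccccc3)c(OCc3ccccc3)cc(OCc3ccccc3)c21 | intermediate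
21 | (S)-5,7-bis(benzyloxy)-8-{2-(benzyloxy)-5-[2-(benzyloxy)benzyl]benzyl}-6-iodo-2-phenylchroman-4-one | O=C1C[C@@H](c2ccccc2)Oc2c(Cc3cc(Cc4ccccc4OCc4ccccc4)ccc3OCc3ccccc3)c(OCc3ccccc3)c(I)c(OCc3ccccc3)c21 | intermediate
22 | (2-(benzyloxy)-5-{2-(benzyloxy)-5-[2-(benzyloxy)benzyl]benzyl}benzyl)zinc chloride (not isolated) | Cl[Zn]Cc1cc(Cc2cc(Cc3ccccc3OCc3ccccc3)ccc2OCc2ccccc2)ccc1OCc1ccccc1 | intermediate
23 | (S)-5,7-bis(benzyloxy)-6-(2-(benzyloxy)-5-{2-(benzyloxy)-5-[2-(benzyloxy)benzyl]benzyl}benzyl)-8-{2-(benzyloxy)-5-[2-(benzyloxy)benzyl]benzyl}-2-phenylchroman-4-one | O=C1C[C@@H](c2ccccc2)Oc2c(Cc3cc(Cc4ccccc4OCc4ccccc4)ccc3OCc3ccccc3)c(OCc3ccccc3)c(Cc3cc(Cc4cc(Cc5ccccc5OCc5ccccc5)ccc4OCc4ccccc4)ccc3OCc3ccccc3)c(OCc3ccccc3)c21 | intermediate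
24 | sarmentosumin D | O=C1C[C@@H](c2ccccc2)Oc2c(Cc3cc(Cc4ccccc4O)ccc3O)c(O)c(Cc3cc(Cc4cc(Cc5ccccc5O)ccc4O)ccc3O)c(O)c21 | target

Total step count: 14. Longest linear sequence: 8 steps (steps 7 to 14 from 9, or steps 1 to 6, 13 and 14 from 1).

Steps most likely to fail

Step 9. Protonation of the aryl anion may outrun acyl transfer, so that the reaction stops at the O-aryl ether. The alkoxide of 14 may fragment by retro-aldol cleavage, or fluoride-induced ring opening and reclosure may erode the C2 configuration. The fallback forms the same two bonds one after the other by known chemistry and sets out from phenol 9. Mitsunobu etherification of 9 with commercial ethyl (R)-3-hydroxy-3-phenylpropanoate (PPh3, DIAD, THF, 0 °C, inversion at the carbinol carbon) should give ethyl (S)-3-[3,5-bis(benzyloxy)phenoxy]-3-phenylpropanoate F1. Saponification (LiOH, THF/H2O, 0 °C) should give (S)-3-[3,5-bis(benzyloxy)phenoxy]-3-phenylpropanoic acid F2. Intramolecular Friedel–Crafts acylation through the mixed anhydride (trifluoroacetic anhydride, CH2Cl2, 0 °C), in which the two ortho carbons are equivalent, returns to the route at 17; steps 7 and 8 are then not needed.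

Step 10. Iodination may be poorly selective between C8 and C6, or may be diverted to the enolisable C3 position. The fallback replaces steric control by chelation control and sets out from 17. One equivalent of BCl3 (CH2Cl2, −78 °C) should cleave only the 5-O-benzyl ether, which is peri to the ketone, to give (S)-7-(benzyloxy)-5-hydroxy-2-phenylchroman-4-one F3. Iodination ortho to the chelated hydroxyl (benzyltrimethylammonium dichloroiodate, CaCO3, CH2Cl2/MeOH, rt) should give (S)-7-(benzyloxy)-5-hydroxy-6-iodo-2-phenylchroman-4-one F4. Negishi coupling with zinc reagent 22 (Pd(OAc)2, SPhos, THF, slow addition to spare the chelated phenol) should give (S)-7-(benzyloxy)-6-(2-(benzyloxy)-5-{2-(benzyloxy)-5-[2-(benzyloxy)benzyl]benzyl}benzyl)-5-hydroxy-2-phenylchroman-4-one F5. NIS then iodinates the last free ring A carbon to give the 8-iodide (S)-7-(benzyloxy)-6-(2-(benzyloxy)-5-{2-(benzyloxy)-5-[2-(benzyloxy)benzyl]benzyl}benzyl)-5-hydroxy-8-iodo-2-phenylchroman-4-one F6. Negishi coupling with zinc reagent 19 should give (S)-7-(benzyloxy)-6-(2-(benzyloxy)-5-{2-(benzyloxy)-5-[2-(benzyloxy)benzyl]benzyl}benzyl)-8-{2-(benzyloxy)-5-[2-(benzyloxy)benzyl]benzyl}-5-hydroxy-2-phenylchroman-4-one F7. Hydrogenolysis under the conditions of step 14 comes back to the route at target 24.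

Step 13. Oxidative addition and transmetalation at the doubly ortho-substituted C6 iodide may be slow, so that protodeiodination and homocoupling of the benzylic zinc reagent take over. The fallback reverses the polarity of the bond formation and sets out from 20, the compound before iodination. Friedel–Crafts benzylation of its only free ring A carbon with benzylic alcohol 7 (Bi(OTf)3 cat., hexafluoroisopropanol, rt) should give 23 directly, where it rejoins the route; no new compound is made.

Further compounds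
F1 | step 9 | ethyl (S)-3-[3,5-bis(benzyloxy)phenoxy]-3-phenylpropanoate | CCOC(=O)C[C@@H](c1ccccc1)Oc1cc(OCc2ccccc2)cc(OCc2ccccc2)c1
F2 | step 9 | (S)-3-[3,5-bis(benzyloxy)phenoxy]-3-phenylpropanoic acid | OC(=O)C[C@@H](c1ccccc1)Oc1cc(OCc2ccccc2)cc(OCc2ccccc2)c1
F3 | step 10 | (S)-7-(benzyloxy)-5-hydroxy-2-phenylchroman-4-one | O=C1C[C@@H](c2ccccc2)Oc2cc(OCc3ccccc3)cc(O)c21
F4 | step 10 | (S)-7-(benzyloxy)-5-hydroxy-6-iodo-2-phenylchroman-4-one | O=C1C[C@@H](c2ccccc2)Oc2cc(OCc3ccccc3)c(I)c(O)c21
F5 | step 10 | (S)-7-(benzyloxy)-6-(2-(benzyloxy)-5-{2-(benzyloxy)-5-[2-(benzyloxy)benzyl]benzyl}benzyl)-5-hydroxy-2-phenylchroman-4-one | O=C1C[C@@H](c2ccccc2)Oc2cc(OCc3ccccc3)c(Cc3cc(Cc4cc(Cc5ccccc5OCc5ccccc5)ccc4OCc4ccccc4)ccc3OCc3ccccc3)c(O)c21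
F6 | step 10 | (S)-7-(benzyloxy)-6-(2-(benzyloxy)-5-{2-(benzyloxy)-5-[2-(benzyloxy)benzyl]benzyl}benzyl)-5-hydroxy-8-iodo-2-phenylchroman-4-one | O=C1C[C@@H](c2ccccc2)Oc2c(I)c(OCc3ccccc3)c(Cc3cc(Cc4cc(Cc5ccccc5OCc5ccccc5)ccc4OCc4ccccc4)ccc3OCc3ccccc3)c(O)c21
F7 | step 10 | (S)-7-(benzyloxy)-6-(2-(benzyloxy)-5-{2-(benzyloxy)-5-[2-(benzyloxy)benzyl]benzyl}benzyl)-8-{2-(benzyloxy)-5-[2-(benzyloxy)benzyl]benzyl}-5-hydroxy-2-phenylchroman-4-one | O=C1C[C@@H](c2ccccc2)Oc2c(Cc3cc(Cc4ccccc4OCc4ccccc4)ccc3OCc3ccccc3)c(OCc3ccccc3)c(Cc3cc(Cc4cc(Cc5ccccc5OCc5ccccc5)ccc4OCc4ccccc4)ccc3OCc3ccccc3)c(O)c21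
F0 | step 13 | none | none
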